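## Retrosynthetic overview
1. 18 ⇒ 17. The seven-membered ring C and the cyclopentane ring D both hang on C3. They come from one C3 radical cascade, and the radical is stored as a C3–O ester.
2. 17 ⇒ 15 closes ring B by C1–C8 tert-alkylation of the triketone. 15 ⇒ 13 is a double methyl addition to an enol δ-lactone.
3. 13 ⇒ 8 + 11. A Michael addition–lactonisation builds the quaternary C5, and the temporary lactone ring fixes C7.
4. 8 ⇒ 6 ⇒ 5. The key disconnection is the C3–O bond, made by enantioselective acyloxylative dearomatisation. It tells C3 from C5, blocks C3, relays chirality to C5, and is erased in the last step.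
5. Ring order: A (phloroglucinol) → temporary lactone → B → C, then D.

Atom labels: the bicyclo[3.3.1]nonane numbering of 17 is used for all compounds. C1 carries isobutyryl, C3 the ester and a prenyl group, C5 geranyl, and C7 a prenyl group. C6 is CH2, C8 is CMe2, and C2, C4 and C9 are C=O.

Assumption: the (R,R)-iodoarene gives (S)-6 and step 6 adds syn to the ester oxygen; if either sense is reversed, the (S,S)-iodoarene is used, because C3 is erased in step 9.

## Route

Step 1
Reactants: 1 phloroglucinol; 2 isobutyryl chloride
Product: 3 phlorisobutyrophenone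
Conditions: AlCl3 (3 equiv), CH2Cl2/MeNO2, 0 → 40 °C
Reagents that add atoms: isobutyryl chloride (2), CC(C)C(=O)Cl
Why: Friedel–Crafts acylation, in which the first acyl group deactivates the ring so the reaction stops at monoacylation; no stereocentre is formed.

Step 2
Reactants: 3 phlorisobutyrophenone; 4 prenyl bromide
Product: 5 3-prenylphlorisobutyrophenone
Conditions: KOH (1.0 equiv), H2O, 0 °C → rt, 4 (0.9 equiv)
Reagents that add atoms: prenyl bromide (4), CC(C)=CCBr
Why: C-alkylation of a phloroglucinol phenolate in water, where hydrogen-bonded oxygen favours attack through carbon and a slight deficit of bromide limits diprenylation; no stereocentre is formed.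

Step 3 (key step)
Reactants: 5 3-prenylphlorisobutyrophenone
Product: 6 (1S)-2,4-dihydroxy-5-isobutyryl-6-oxo-1-prenylcyclohexa-2,4-dien-1-yl pivalate
Conditions: (R,R)-2-iodo-1,3-bis[1-(mesitylcarbamoyl)ethoxy]benzene (1.15 equiv), urea·H2O2 (1.1 equiv), Piv2O (1.3 equiv), CH2Cl2, rt, 16 h; then 5, CH2Cl2/HFIP 9:1, 4 Å MS, −40 °C
Reagents that add atoms: pivalic anhydride, CC(C)(C)C(=O)OC(=O)C(C)(C)C
Why: Proposed new method: the unchelated C4–OH exchanges onto the trivalent iodine centre of the bis(pivaloyloxy)iodane pre-formed in the flask (all peroxide is consumed before the alkene-bearing substrate is added), the hydrogen-bonded lactamide arms shield one face, and pivalate is transferred to the ortho carbon that carries the prenyl group, because that carbon best stabilises the developing phenoxenium charge and gives a product that cannot re-aromatise, which forms the C3–O bond and sets C3 as S; the closest known reaction types are the Wessely acyloxylation of phenols and the hydroxylative or spirolactonising phenol dearomatisations mediated by chiral aryl-λ3-iodanes, neither shown for an intermolecular carboxylate or for an acylphloroglucinol.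

Step 4
Reactants: 6 pivalate dienone; 7 geranyl bromide
Product: 8 (1S)-3-geranyl-2,4-dihydroxy-5-isobutyryl-6-oxo-1-prenylcyclohexa-2,4-dien-1-yl pivalate
Conditions: 7 (1.05 equiv), K2CO3 (1.1 equiv), acetone, 0 °C → rt
Reagents that add atoms: geranyl bromide (7), CC(C)=CCC/C(C)=C/CBr
Why: SN2 C-allylation of a vinylogous acid, in which C3 is quaternary and C1 is acyl-deactivated, so C5 is the only free nucleophilic carbon and direct displacement keeps the E alkene; no new stereocentre is formed.

Step 5
Reactants: 9 2-(bromomethyl)acrylic acid; 10 2-methylprop-1-enylmagnesium bromide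
Product: 11 5-methyl-2-methylidenehex-4-enoic acid
Conditions: NaH (1.0 equiv), THF, 0 °C; then 10 (1.2 equiv), CuI (10 mol%), −30 → 0 °C; aq HCl
Reagents that add atoms: 2-methylprop-1-enylmagnesium bromide (10), CC(C)=C[Mg]Br
Why: Copper-catalysed allylic substitution of the carboxylate salt, where the SN2 and SN2' pathways give the same product; no stereocentre is formed.

Step 6
Reactants: 8 geranylated dienone; 11 acrylic acid
Product: 13 (3R,4aS,6S)-4a-geranyl-8-isobutyryl-2,5,7-trioxo-3,6-diprenyl-3,4,4a,5,6,7-hexahydro-2H-chromen-6-yl pivalate, via mixed pivalic anhydride 12 (not isolated)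
Conditions: 11, PivCl (1.05 equiv), iPr2NEt (2.2 equiv), CH2Cl2, 0 °C; then 8, 3,4-dihydro-2H-pyrimido[2,1-b]benzothiazole (20 mol%), rt; then DBU (10 mol%), rt
Reagents that add atoms: acid 11, C=C(CC=C(C)C)C(=O)O
Why: Michael addition–lactonisation of an α,β-unsaturated acyl ammonium ion with a 2-substituted cyclic 1,3-dicarbonyl, in which C5 attacks the unsubstituted CH2 terminus syn to the small ester oxygen and anti to the C3 prenyl chain (sets C5), only the C9 enol oxygen can lactonise because C4 then lies between two quaternary carbons, and DBU equilibrates the lactone α-carbon to the isomer with equatorial prenyl trans to the axial geranyl group (sets C7).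

Step 7
Reactants: 13 enol δ-lactone
Product: 15 (1S,3S)-3-geranyl-4-hydroxy-3-[(2R)-2-(2-hydroxypropan-2-yl)-5-methylhex-4-enyl]-5-isobutyryl-2,6-dioxo-1-prenylcyclohex-4-en-1-yl pivalate, via methyl ketone 14 (not isolated)
Conditions: MeMgBr (2.6 equiv), CeCl3 (2.6 equiv), THF, −78 → −30 °C; aq NH4Cl
Reagents that add atoms: methylmagnesium bromide, C[Mg]Br
Why: Double Grignard addition to an activated enol ester, in which the triketonate leaving group (pKa about 5) makes the lactone carbonyl the most electrophilic site and, once released, masks C2, C9 and the isobutyryl carbonyl as an enolate, while C4 and the tertiary pivalate are too hindered to react and CeCl3 suppresses enolisation so C7 is kept.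

Step 8
Reactants: 15 tertiary carbinol
Product: 17 (1S,3S,5S,7R)-5-geranyl-1-isobutyryl-8,8-dimethyl-2,4,9-trioxo-3,7-diprenylbicyclo[3.3.1]nonan-3-yl pivalate, via bis(trimethylsilyl) ether 16 (not isolated)
Conditions: TMSOTf (2.4 equiv), 2,6-di-tert-butyl-4-methylpyridine (2.2 equiv), CH2Cl2, −78 → −20 °C
Reagents that add atoms: none
Why: Intramolecular Mukaiyama–Reetz α-tert-alkylation (SN1), in which the excess TMSOTf ionises the tertiary silyl ether, the silylated enol reacts through carbon C1 (C3 is blocked, so no closure there), the tether allows one face only (sets C1), and the hindered base removes protons so C7 cannot epimerise through alkene re-protonation and the other alkenes are left alone.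

Step 9
Reactants: 17 bicyclic pivalate
Product: 18 target CNP0379246.1
Conditions: fac-Ir(ppy)3 (1 mol%), Hantzsch ester (1.3 equiv, slow addition), MeCN, 450 nm LED, 25 °C, degassed
Reagents that add atoms: none
Why: Photoredox reductive scission of an α-acyloxy ketone followed by a tin-free reductive radical cyclisation, in which the C3 radical can be reached only on its endo face by the CH terminus of the axial C7 prenyl group (7-exo-trig, sets C3 and the ring-fusion CH in the fold with the CMe2 end turned to the C2 side, as in the natural cage), the tertiary radical closes 5-exo-trig on the C3 prenyl group with the new CMe2 radical on the convex face (sets the isopropyl-bearing CH), Hantzsch ester delivers the last hydrogen, and the equatorial bridgehead geranyl group cannot reach C3.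

## Compound list
1 | phloroglucinol | Oc1cc(O)cc(O)c1 | starting material
2 | isobutyryl chloride | CC(C)C(=O)Cl | starting material
3 | phlorisobutyrophenone | CC(C)C(=O)c1c(O)cc(O)cc1O | intermediate
4 | prenyl bromide | CC(C)=CCBr | starting material
5 | 3-prenylphlorisobutyrophenone | CC(C)=CCc1c(O)cc(O)c(C(=O)C(C)C)c1O | intermediate
6 | (S)-C3 pivalate dienone | CC(C)=CC[C@@]1(OC(=O)C(C)(C)C)C(=O)C(C(=O)C(C)C)=C(O)C=C1O | intermediate
7 | geranyl bromide | CC(C)=CCC/C(C)=C/CBr | starting material
8 | C5-geranyl (S)-C3 pivalate dienone | CC(C)=CCC/C(C)=C/CC1=C(O)[C@](CC=C(C)C)(OC(=O)C(C)(C)C)C(=O)C(C(=O)C(C)C)=C1O | intermediate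
9 | 2-(bromomethyl)acrylic acid | C=C(CBr)C(=O)O | starting material
10 | 2-methylprop-1-enylmagnesium bromide | CC(C)=C[Mg]Br | starting material
11 | 5-methyl-2-methylidenehex-4-enoic acid | C=C(CC=C(C)C)C(=O)O | intermediate
12 | mixed pivalic anhydride of 11 | C=C(CC=C(C)C)C(=O)OC(=O)C(C)(C)C | intermediate
13 | enol δ-lactone (C7 R, C5 S, C3 S) | CC(C)=CCC/C(C)=C/C[C@]12C[C@@H](CC=C(C)C)C(=O)OC1=C(C(=O)C(C)C)C(=O)[C@](OC(=O)C(C)(C)C)(CC=C(C)C)C2=O | intermediate
14 | ring-opened methyl ketone | CC(C)=CCC/C(C)=C/C[C@]1(C[C@@H](CC=C(C)C)C(C)=O)C(O)=C(C(=O)C(C)C)C(=O)[C@](OC(=O)C(C)(C)C)(CC=C(C)C)C1=O | intermediate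
15 | tertiary carbinol | CC(C)=CCC/C(C)=C/C[C@]1(C[C@@H](CC=C(C)C)C(C)(C)O)C(O)=C(C(=O)C(C)C)C(=O)[C@](OC(=O)C(C)(C)C)(CC=C(C)C)C1=O | intermediate
16 | bis(trimethylsilyl) ether of 15 | CC(C)=CCC/C(C)=C/C[C@]1(C[C@@H](CC=C(C)C)C(C)(C)O[Si](C)(C)C)C(O[Si](C)(C)C)=C(C(=O)C(C)C)C(=O)[C@](OC(=O)C(C)(C)C)(CC=C(C)C)C1=O | intermediate
17 | (1S,3S,5S,7R)-bicyclo[3.3.1]nonanetrione C3 pivalate with endo C7 prenyl | CC(C)=CCC/C(C)=C/C[C@]12C[C@@H](CC=C(C)C)C(C)(C)[C@](C(=O)C(C)C)(C1=O)C(=O)[C@](OC(=O)C(C)(C)C)(CC=C(C)C)C2=O | intermediate
18 | CNP0379246.1 (C1 S, C3 S, C5 R, C7 R, ring-fusion CH R, isopropyl-bearing CH R) | CC(C)=CCC/C(C)=C/C[C@@]12C[C@H]3C[C@@H]4C(C)(C)[C@@H](C(C)C)C[C@]4(C1=O)C(=O)[C@@](C(=O)C(C)C)(C2=O)C3(C)C | target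

## Step count and risks
Total step count: 9. Longest linear sequence: 8 (steps 1–4 and 6–9).

**Step 3 (the proposed new step).**
- Risks are attack at the free C5–H, loss of a benzylic proton to an ortho-quinone methide followed by chromene formation, and low enantioselectivity.
- Fallback with known chemistry, starting from 5: a Wessely oxidation with Pb(OAc)4 in pivalic acid/CH2Cl2 gives the racemic pivalate F1.
- F1 is a strong vinylogous acid. It is resolved by preparative chiral SFC or by crystallisation of its cinchonidine salt. The route is rejoined at 6.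

**Step 8.**
- Two quaternary carbons are joined through a boat-like closure, because the C7 prenyl group is endo.
- Elimination, capture by the C9 oxygen, or attack by the proximal geranyl alkene can compete.
- Fallback from 15: catalytic camphorsulfonic acid in CH2Cl2 first closes the carbinol onto the C9 enol oxygen, giving the 2,2-dimethylpyran enol ether F2 through a chair with equatorial prenyl.
- Me2AlCl in CH2Cl2 then ionises the tertiary C–O bond inside a tight ion pair and recombines it at C1. This is a 1,3 oxygen-to-carbon transposition of the Petasis–Ferrier kind. The route is rejoined at 17.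

**Step 9.**
- Risks are premature hydrogen transfer to the C3 radical and the facial choice at the prenyl CH.
- The tether does not secure the C2-side fold over the C4-side fold. My steric estimate finds a contact between a methyl of the prenyl CMe2 end and the equatorial C8 methyl in the required C2-side fold, so the C4-side fold (wrong epimers at the ring-fusion CH and the isopropyl-bearing CH) may predominate. The two folds give diastereomers that would have to be separated.
- Fallback from 17: SmI2 in THF/MeOH removes the pivalate and gives the C3–H enol F3.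
- Mn(OAc)3·2H2O with Cu(OAc)2 in AcOH then runs the oxidative radical cyclisation, ending in the isopropenyl cage F4.
- H2 with RhCl(PPh3)3 in benzene saturates only the 1,1-disubstituted alkene. The route is rejoined at 18. This fallback has the same fold issue.

## Further compounds
F1 | step 3 | racemic 6 | CC(C)=CCC1(OC(=O)C(C)(C)C)C(=O)C(C(=O)C(C)C)=C(O)C=C1O
F2 | step 8 | 2,2-dimethylpyran enol ether (oxygen-cyclised isomer of 17) | CC(C)=CCC/C(C)=C/C[C@]12C[C@@H](CC=C(C)C)C(C)(C)OC1=C(C(=O)C(C)C)C(=O)[C@](OC(=O)C(C)(C)C)(CC=C(C)C)C2=O
F3 | step 9 | C3–H enol of the endo bicyclo[3.3.1]nonanetrione | CC(C)=CCC/C(C)=C/C[C@]12C[C@@H](CC=C(C)C)C(C)(C)[C@](C(=O)C(C)C)(C1=O)C(=O)C(CC=C(C)C)=C2O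
F4 | step 9 | isopropenyl analogue of 18 | CC(C)=CCC/C(C)=C/C[C@@]12C[C@H]3C[C@@H]4C(C)(C)[C@@H](C(C)=C)C[C@]4(C1=O)C(=O)[C@@](C(=O)C(C)C)(C2=O)C3(C)C
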